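(The earlier runs and the new flask were computed with made-up constants; noise was put on by code.)

The flask held 2.0 M of starting material, 1.00 M of coupling partner and 100 mM of free catalyst, so coupling partner was the limiting reagent of the charge, and I began from its balance.

| setting | oak | elm | flask |
|---|---|---|---|
| starting material | 2 M | 2 M | 2.0 M |
| coupling partner | 1 M | 0.50 M | 1.00 M |
| free catalyst | 100 mM | 100 mM | 100 mM |
| temperature | −20 °C | −14 °C | −20 °C |
| remark | the very flask that is asked about, followed so far | run made earlier |  |
| time |  |  | 12 h |

oak run (percent of the starting material charged): time / h: product / % = 2.50: 11.5; 5.00: 12.7; 8.00: 12.5; 10.0: 12.9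

elm run (percent of the starting material charged): time / min: product / % = 25.0: 3.1; 50.0: 4.4; 80.0: 5.9; 120: 5.8

(scatter of a reading: 0.3 percentage points)

- ochre: at 12 h add coupling partner, 50.0% of the amount charged, then wait 6.0 h
- blue: at 12 h take out 90% of the product then present, then wait 6.0 h
- violet: change nothing and wait 6.0 h more
- grey: at 12 h add free catalyst, 100% of the amount charged, then wait 6.0 h
- red: at 12 h raise the temperature by 15 K, then wait 6.0 h

- product that was removed still counts
- the analysis behind the earlier runs scatters by 0.3 percentage points, standard deviation
- steps thought possible: coupling partner + free catalyst -> catalyst intermediate A; catalyst intermediate A <-> catalyst intermediate B; starting material + catalyst intermediate B -> catalyst intermediate C; catalyst intermediate C -> free catalyst + product; free catalyst -> spent catalyst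
- additions bring no volume worth counting

* product, in percent of the starting material first charged, at 12 h
* the option that brings most further product ("none" if no option brings more than 2 percentage points) (ochre / blue / violet / grey / red / none)
* product present, with what was taken out counted in, in percent of the starting material first charged, after blue
* product present, with what was taken out counted in, in percent of the starting material first charged, after red

Each round of the catalyst takes one coupling partner and gives one product, and free catalyst can either be captured by coupling partner or be lost to spent catalyst. I took capture over loss to be s[coupling partner]. Dividing the two rates and following them until the charged catalyst has become spent catalyst gives ln([coupling partner]start/[coupling partner]end) = s[catalyst charged]. In oak, the readings from 5.00 h on averaged 12.7%. That is 0.254 M of product, a turnover number of 2.54, and it left 0.746 M of coupling partner. So the reading was s = 2.93 M⁻¹, the captures per loss at one molar of coupling partner. Elm, with 0.50 M at −14 °C, gave 2.67 M⁻¹ by the same reckoning, and I carried oak's value, read at the flask's own temperature.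

In slow motion, oak ran like this. In the first instants, 100 mM of catalyst was free and [coupling partner] stood at 1 M, so capture led loss by 2.93 to one on my reading. By 2.50 h product already read 11.5%, and each round lowered that ratio a little, towards 2.19 to one. At the end, product moved 0.2 percentage points between 5.00 h and 10.0 h, less than the scatter, although 0.746 M of coupling partner and 1.75 M of starting material stood by. I therefore took the catalyst to have left its round.

The flask repeats oak, so I committed to 12.7% at 12 h, and to no gain from ochre, blue, violet or red, since each leaves the catalyst as it stood. Grey restarts the balance from 0.746 M, so I reckoned a gain of 9.5 points, above the margin.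

The forecast gave 12.7%, 12.7% after blue, 12.7% after red, and grey as best, and it said of the levelling off that this “points to catalyst death”.

The flask gave 12.9% at 12 h, 12.9% after blue and 12.9% after red, and grey brought 9.5 points against my 9.5 points.

    coupling partner + free catalyst → catalyst intermediate A (k = 0.0659 M⁻¹ min⁻¹, Ea = 58.0 kJ mol⁻¹)
    catalyst intermediate A ⇌ catalyst intermediate B (K = 2.15, k = 0.437 min⁻¹, Ea = 66.0 kJ mol⁻¹, ΔH = −27.0 kJ mol⁻¹)
    starting material + catalyst intermediate B → catalyst intermediate C (k = 0.224 M⁻¹ min⁻¹, Ea = 42.0 kJ mol⁻¹)
    catalyst intermediate C → free catalyst + product (k = 0.364 min⁻¹, Ea = 63.0 kJ mol⁻¹)
    free catalyst → spent catalyst (k = 0.0221 min⁻¹, Ea = 68.0 kJ mol⁻¹)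
    (constants at −20 °C)

At the start of the flask, free catalyst went to catalyst intermediate A 3.0 times as fast as to spent catalyst. By 6.00 h spent catalyst held 99.5% of the catalyst charged, while coupling partner stood at 74.3% of its charge. On the neighbour charged with 2.5 M of coupling partner, s gives 31.8% of product; the computed neighbour gave 32.2%.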